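At early times the starting complex takes up incoming ligand, and the complex with one exchanged soon competes for the same ligand. Let m and a be the fractions of the charge held as starting complex and as complex with one exchanged, and let s be the ratio of the second step's rate constant to the first's. If these two forward steps act, ligand cancels from the quotient of their rates. So, with these two steps, a follows from m: a equals m^s minus m, divided by one minus s. Its peak is s raised to the power s/(one minus s).

all flasks: starting complex 30 mM
- dusk: incoming ligand 13 mM; leaving ligand 30 mM; run made earlier
- autumn: incoming ligand 55 mM; leaving ligand 30 mM; run made earlier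
- north-west: incoming ligand 24.0 mM; leaving ligand 30.0 mM; time 3.0 d
- west: incoming ligand 30.0 mM; leaving ligand 30.0 mM; time 3.0 d
- north-east: incoming ligand 90.0 mM; leaving ligand 30.0 mM; time 3.0 d

| run | time / d | complex with one exchanged / % | complex with four exchanged / % |
|---|---|---|---|
| dusk | 0.833 | 33.6 | 0 |
| dusk | 1.67 | 37.7 | 0.4 |
| dusk | 2.50 | 39.1 | 0.2 |
| dusk | 3.00 | 40.0 | 0 |
| autumn | 0.417 | 66.9 | 0 |
| autumn | 1.04 | 70.0 | 0.3 |
| autumn | 2.08 | 60.1 | 2.1 |
| autumn | 3.00 | 54.0 | 2.7 |

(standard deviation of a reading: 0.3 percentage points)
- amount of complex with one exchanged at the end, in percent of the starting complex charged, for each flask in turn (north-west, west, north-east)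

Taking the autumn run's highest reading, 70.0% at 1.04 d, as its peak, we set s = 0.167, the selectivity ratio (inverse selectivity factor), since that s gives a peak of 69.9%. The dusk run read 40.0% at 3.00 d, below its ligand ceiling of 43.3%.

The west flask charges 1.00 ligand per complex. We assume that ligand is used up, that exchange stops at two, and that a sits near its flat peak. The balance then gives m = 15.1%, and the rule gives a = 69.5%.

The forecast differs from our west figure: it gave 59%, 66% and 14%, with the north-west and west flasks “close to first-step equilibrium by 3 d”.

The flasks give 63.0%, 69.3% and 23.3%, and the gap is widest in the north-east flask, 9.3 percentage points.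

    starting complex + incoming ligand → leaving ligand + complex with one exchanged (k = 0.00102 L mol⁻¹ s⁻¹)
    complex with one exchanged + incoming ligand → leaving ligand + complex with two exchanged (k = 1.58 × 10⁻⁴ L mol⁻¹ s⁻¹)
    complex with two exchanged + incoming ligand → leaving ligand + complex with three exchanged (k = 9.13 × 10⁻⁵ L mol⁻¹ s⁻¹)
    complex with three exchanged + incoming ligand → leaving ligand + complex with four exchanged (k = 4.19 × 10⁻⁴ L mol⁻¹ s⁻¹)
    starting complex + complex with two exchanged → side product (k = 1.20 × 10⁻⁴ L mol⁻¹ s⁻¹)

In the west flask, with 4.0% of the incoming ligand left, the simulated m of 16.2% puts the rule at 69.2% against 69.3%. In the north-west flask, the simulated 28.1% gives 63.4% against 63.0%. In the north-west flask the half-life of starting complex by the first step grows from 0.60 d at 0.280 d to 16 d at 3.00 d, with 2.0% of the incoming ligand left. At that time in the north-west flask, the first step still uses incoming ligand 2.9 times as fast as the second.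

The earlier runs and the new flask stem from a simulated flask with constants of no real substance, noise included.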